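**Plan**

1. Atoms carry the numbers of the target SMILES (C1–C27, O8, O19, O20, N25); ring A = O8/C3–C7, B = N25/C24/C23/C6/C9/C27, C = C6/C9–C13/C23, D = C12–C16, E = C13/C14/C17/C22/C23; CIP descriptors use these numbers.
2. Cuts, last bond first: C24 back to the lactam C=O; ring A at O8–C3 (enol ether from a δ-hydroxy ketone), C4=C5 (olefination), C6–C7 (formaldehyde aldol) and C6–C5 (one-carbon homologation of a C6 ketone); ring E at C14–C17; ring B at N25–C24 and C9–C27; then C23–C22, C23–C24 and ring D (C13–C14, with C12–C16) back to cycloheptane-1,3-dione.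
3. Enabling feature: C17 is a methine that carries only the methyl ester outside ring E, and the allylic CH2 C14 of cyclopentene ring D is the fifth atom along C17–C22–C23–C13–C14, so a carbenoid at C17 that inserts into C14–H closes ring E.
4. Forward: ring C is bought, ring D is annulated (Stork–Danheiser), C24 and the C22–C17–C18 arm are placed on C23, ring B is closed by Mannich reaction and lactamisation, ring E by the C–H insertion, ring A by cyclodehydration, and the lactam is reduced last.
5. Stereochemistry: C23 from a catalyst-controlled Michael addition; C9 follows because the lactam bridge can only close cis; C14 from the geometry of the insertion; C17 from kinetic protonation of the ester enolate on the convex face; C6 from formaldehyde attack on the lactam face, the other face being screened by ring E and the C17 ester.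

Key step: step 11

Assumption: in β-keto ester 10 and its dienolate the alkene rests in the tetrasubstituted C12=C13 position (the thermodynamic site); should the C13=C14 isomer intrude, 10 is equilibrated with Et3N before step 7.

**Route**

Step 1
Reactants: 1 cycloheptane-1,3-dione; 2 2-methylpropan-1-ol
Product: 3 3-(2-methylpropoxy)cyclohept-2-en-1-one
Conditions: p-TsOH·H2O (cat.), toluene, reflux, Dean–Stark
Reagents that add atoms: none
Why: Acid-catalysed enol etherification of a cyclic 1,3-dione (vinylogous ester formation) is driven by azeotropic removal of water and differentiates the two carbonyls for the Stork–Danheiser sequence.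

Step 2
Reactants: 3 3-(2-methylpropoxy)cyclohept-2-en-1-one; 4 1-chloro-3-iodopropane
Product: 5 7-(3-chloropropyl)-3-(2-methylpropoxy)cyclohept-2-en-1-one (racemic)
Conditions: LiN(i-Pr)2, THF, −78 °C; then 4, DMPU, −78 → −20 °C
Reagents that add atoms: none
Why: Kinetic deprotonation of a vinylogous ester takes place at the α′ carbon (Stork–Danheiser alkylation) and the enolate displaces iodide in preference to chloride, so the chloride is kept for the next step.

Step 3
Reactants: 5 7-(3-chloropropyl)-3-(2-methylpropoxy)cyclohept-2-en-1-one
Product: 6 7-(3-iodopropyl)-3-(2-methylpropoxy)cyclohept-2-en-1-one (racemic)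
Conditions: NaI, acetone, reflux
Reagents that add atoms: sodium iodide, [Na+].[I-]
Why: Finkelstein exchange, driven by precipitation of NaCl, gives the primary iodide needed for fast iodine–lithium exchange.

Step 4
Reactants: 6 7-(3-iodopropyl)-3-(2-methylpropoxy)cyclohept-2-en-1-one
Product: 8 2,3,6,7,8,8a-hexahydroazulen-5(1H)-one (racemic), via bicyclic tertiary alcohol 7 (not isolated)
Conditions: t-BuLi (2.1 equiv), Et2O/pentane, −78 °C → rt; then 2 M HCl, THF, rt
Reagents that add atoms: water, O
Why: Iodine–lithium exchange outruns addition of t-BuLi to the weakly electrophilic vinylogous ester carbonyl, the primary alkyllithium adds intramolecularly (1,2) to close ring D, and acid hydrolysis with loss of water transposes the enone (Stork–Danheiser enone synthesis).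

Step 5
Reactants: 8 2,3,6,7,8,8a-hexahydroazulen-5(1H)-one
Product: 9 4-iodo-2,3,6,7,8,8a-hexahydroazulen-5(1H)-one (racemic)
Conditions: I2, pyridine/CH2Cl2 (1:1), 0 °C → rt
Reagents that add atoms: iodine, II
Why: α-Iodination of a cyclic enone by pyridine conjugate addition, iodination of the enolate and elimination (Baylis–Hillman-type pathway) can only place the halogen on the α-vinylic carbon C23, which settles the C23-versus-C9 question that acylation of an enone enolate would leave open.

Step 6
Reactants: 9 4-iodo-2,3,6,7,8,8a-hexahydroazulen-5(1H)-one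
Product: 10 methyl 5-oxo-1,2,3,4,5,6,7,8-octahydroazulene-4-carboxylate (racemic; enolisable)
Conditions: Pd(OAc)2 (5 mol %), PPh3 (10 mol %), CO (1 atm), MeOH, Et3N, DMF, 60 °C
Reagents that add atoms: carbon monoxide, [C-]#[O+]; methanol, CO
Why: Palladium-catalysed alkoxycarbonylation (oxidative addition of zerovalent palladium into the vinyl C–I bond, CO insertion, methanolysis) installs C24, and the first-formed 2-methoxycarbonyl enone should tautomerise under Et3N to the enolisable β-keto ester with the alkene in the tetrasubstituted C12=C13 position.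

Step 7
Reactants: 10 methyl 5-oxo-1,2,3,4,5,6,7,8-octahydroazulene-4-carboxylate; 11 1,1,1,3,3,3-hexafluoropropan-2-yl prop-2-enoate
Product: 13 methyl (4R)-4-(3-methoxy-3-oxopropyl)-5-oxo-1,2,3,4,5,6,7,8-octahydroazulene-4-carboxylate, via hexafluoroisopropyl ester 12 (not isolated)
Conditions: quinidine- or quinine-derived 9-amino(9-deoxy)-epi thiourea bearing a 3,5-bis(trifluoromethyl)phenyl group (10 mol %, pseudo-enantiomer giving C23 R), toluene, −20 °C; then MeOH, Et3N, DMAP (cat.), rt
Reagents that add atoms: methanol, CO
Why: Bifunctional cinchona thiourea catalysis of the Michael addition of a cyclic α-substituted β-keto ester to an activated acrylic ester is an established way to all-carbon quaternary centres; the quinuclidine forms the ion-paired dienolate, which is alkylated at its α-carbon C23 on the face left open by the catalyst (C23 R), and base-catalysed methanolysis then turns the active ester into the methyl ester.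

Step 8
Reactants: 13 methyl (4R)-4-(3-methoxy-3-oxopropyl)-5-oxo-1,2,3,4,5,6,7,8-octahydroazulene-4-carboxylate
Product: 14 methyl (4R)-4-(3-methoxy-3-oxopropyl)-5-[(trimethylsilyl)oxy]-1,2,3,4,7,8-hexahydroazulene-4-carboxylate
Conditions: Me3SiOTf (1.3 equiv), Et3N, CH2Cl2, 0 °C; pentane, filtration
Reagents that add atoms: trimethylsilyl trifluoromethanesulfonate, C[Si](C)(C)OS(=O)(=O)C(F)(F)F
Why: Soft enolisation with a silyl triflate and an amine silylates the ketone, which can enolise only toward C9 because C23 is quaternary, and leaves both esters untouched.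

Step 9
Reactants: 14 silyl enol ether; 15 1,3,5-trimethyl-1,3,5-triazinane
Product: 17 (9R,23R)-bicyclic keto lactam ester, via amino ketone 16 (not isolated)
Conditions: 15 (0.4 equiv), Me3SiOTf (0.2 equiv), CH2Cl2, −78 → 0 °C; aq. NaHCO3; then toluene, 2-hydroxypyridine (cat.), 90 °C
Reagents that add atoms: none
Why: Mukaiyama–Mannich reaction of the silyl enol ether with N-methylmethaniminium released from the triazinane gives the β-(methylamino) ketone, whose amine then acylates on the C24 ester (six-membered lactamisation of a δ-amino ester, against an eight-membered ring at C18) to close ring B; only the C9 epimer with the aminomethyl group cis to C24 can close and the other epimerises through the enol, so C9 follows from C23, and a plain iminium ion, unlike an N-acyliminium ion, leaves the C12=C13 alkene alone.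

Step 10
Reactants: 17 (9R,23R)-bicyclic keto lactam ester
Product: 19 (9R,23R)-α-diazo ester, via trifluoroacetyl ester 18 (not isolated)
Conditions: LiN(SiMe3)2, THF, −78 °C; CF3CO2CH2CF3; then MeSO2N3, Et3N, H2O (1 equiv), MeCN, rt
Reagents that add atoms: methanesulfonyl azide, CS(=O)(=O)N=[N+]=[N-]; 2,2,2-trifluoroethyl trifluoroacetate, O=C(OCC(F)(F)F)C(F)(F)F
Why: Deacylative (Regitz-type, detrifluoroacetylative) diazo transfer works here because C17 is the only enolisable position (C9–H is a bridgehead hydrogen lying in the plane of the C6 carbonyl and the lactam has no α-hydrogen), so Claisen trifluoroacetylation and azide transfer with loss of the trifluoroacetyl group place the diazo group on C17.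

Step 11
Reactants: 19 (9R,23R)-α-diazo ester
Product: 21 (9R,14R,17R,23R)-tetracyclic keto lactam ester, via 17-epi tetracycle 20 (not isolated)
Conditions: Rh2(O2CCPh3)4 (1 mol %), CH2Cl2, −40 °C → rt, slow addition of 19; concentrate; then KN(SiMe3)2, THF, −78 °C; 2,6-di-tert-butyl-4-methylphenol, −78 °C
Reagents that add atoms: none
Why: Rh2(O2CCPh3)4 expels N2 from 19 to give the electrophilic rhodium carbenoid at C17, which inserts into the allylic C14–H bond through a three-centre, hydride-transfer-like transition state with retention at C14 (intramolecular carbenoid C–H insertion of an α-diazo ester, the known route to cyclopentanecarboxylates). Ring E closes in the 1,5 mode, a five-membered ring formed through the six-centre array C17–C22–C23–C13–C14–H. C14 is controlled by the cage: the arm on bridgehead C23 should reach the C14–H on the face of ring D turned toward the C6 bridge, because reaching the other face would force the lactam carbonyl carbon C24 into the plane of the alkene against the C11 methylene, so C17 bonds on the C6 face. C17 is expected to form mainly with the ester trans to C15 (20) and is then set by deprotonation with KN(SiMe3)2 and protonation of the enolate by the bulky phenol from the open convex face, which leaves the ester on the concave face as in the target, whichever epimer the insertion gave. The step needs insertion to beat 1,2-hydride shift from C22, other C–H bonds and the flanking heteroatoms: bulky triphenylacetate ligands and low temperature are the known means of suppressing hydride shift for α-alkyl diazo esters, C14–H is the only activated C–H five atoms away (C9–H is a bridgehead bond pointing outward, C6 and C24 carry no hydrogen), the amide nitrogen cannot form an ylide and cyclopropanation of C12=C13 would need a four-membered tether. Capture of the carbenoid by the C6 or C24 carbonyl oxygen is the weak point and is taken up at the end.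

Step 12
Reactants: 21 (9R,14R,17R,23R)-tetracyclic keto lactam ester; 22 (methoxymethyl)triphenylphosphonium chloride
Product: 24 C6-formyl lactam ester (formyl carbon = C5; both C6 epimers), via methyl enol ether 23 (not isolated)
Conditions: 22 (3 equiv), KOt-Bu (2.8 equiv), THF, 0 → 45 °C; then 2 M HCl, THF, rt
Reagents that add atoms: water, O
Why: Wittig methoxymethylenation suits a non-enolisable ketone and acid hydrolysis of the enol ether gives the one-carbon homologated aldehyde, whose C6 configuration is of no consequence because C6 is made planar in the next step; the C17 ester should keep its configuration since base is kept in deficit and any reprotonation would again come from the convex face.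

Step 13
Reactants: 24 C6-formyl lactam ester; 25 formaldehyde (37 % in water)
Product: 26 (6R,9S,14R,17R,23R)-C6-formyl C6-hydroxymethyl lactam ester
Conditions: K2CO3 (0.3 equiv), THF/H2O, 0 °C → rt
Reagents that add atoms: none
Why: Crossed aldol addition (Tollens-type α-hydroxymethylation) of the α-branched aldehyde to non-enolisable formaldehyde creates the quaternary C6, and formaldehyde should approach the exocyclic enolate over the flat lactam bridge of ring B because the face over ring C is screened by ring E and the concave C17 ester, which places C7 over ring B as in the target.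

Step 14
Reactants: 26 hydroxymethyl aldehyde; 27 diethyl (2-oxobutyl)phosphonate
Product: 28 (6S,9S,14R,17R,23R)-(E)-enone
Conditions: LiCl, i-Pr2NEt, MeCN, rt
Reagents that add atoms: none
Why: Horner–Wadsworth–Emmons olefination under the mild Masamune–Roush conditions adds C4 to C1 as the (E)-enone without retro-aldol loss of formaldehyde from the β-hydroxy aldehyde.

Step 15
Reactants: 28 (E)-enone
Product: 29 (6S,9S,14R,17R,23R)-δ-hydroxy ketone
Conditions: H2 (1 atm), 5 % Pd/C, EtOAc, rt
Reagents that add atoms: none
Why: Catalytic hydrogenation saturates the 1,2-disubstituted enone alkene far faster than the tetrasubstituted C12=C13 alkene and leaves the δ-hydroxy ketone in equilibrium with its lactol.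

Step 16
Reactants: 29 δ-hydroxy ketone
Product: 30 (6S,9S,14R,17R,23R)-pentacyclic lactam (24-oxo target)
Conditions: PPTS (10 mol %), toluene, 4 Å molecular sieves, 80 °C
Reagents that add atoms: none
Why: Acid-catalysed cyclodehydration of the δ-hydroxy ketone through its six-membered lactol gives the endocyclic enol ether of ring A, the preferred alkene position for a 6-alkyl-3,4-dihydro-2H-pyran under equilibrating acid.

Step 17
Reactants: 30 pentacyclic lactam
Product: 32 CNP0159589.2, via silyl hemiaminal 31 (not isolated)
Conditions: IrCl(CO)(PPh3)2 (2 mol %), (Me2SiH)2O (3 equiv), toluene, rt; then NaBH4, MeOH, 0 °C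
Reagents that add atoms: 1,1,3,3-tetramethyldisiloxane, C[SiH](C)O[SiH](C)C
Why: Iridium-catalysed hydrosilylation takes a tertiary lactam to the O-silyl hemiaminal chemoselectively beside the methyl ester, and because C24 has no α-hydrogen the hemiaminal ionises in methanol to the iminium ion that borohydride reduces, a sequence free of acid that spares the enol ether of ring A.

**Compound list**

A change of descriptor at C9 or C23 between neighbouring compounds reflects changed CIP priorities, not inversion.

1 | cycloheptane-1,3-dione | O=C1CCCCC(=O)C1 | starting material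
2 | 2-methylpropan-1-ol | CC(C)CO | starting material
3 | 3-(2-methylpropoxy)cyclohept-2-en-1-one | CC(C)COC1=CC(=O)CCCC1 | intermediate
4 | 1-chloro-3-iodopropane | ClCCCI | starting material
5 | 7-(3-chloropropyl)-3-(2-methylpropoxy)cyclohept-2-en-1-one (racemic) | CC(C)COC1=CC(=O)C(CCCCl)CCC1 | intermediate
6 | 7-(3-iodopropyl)-3-(2-methylpropoxy)cyclohept-2-en-1-one (racemic) | CC(C)COC1=CC(=O)C(CCCI)CCC1 | intermediate
7 | 7-(2-methylpropoxy)-1,2,3,3a,4,5,6,8a-octahydroazulen-8a-ol (racemic; not isolated) | OC12C=C(OCC(C)C)CCCC1CCC2 | intermediate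
8 | 2,3,6,7,8,8a-hexahydroazulen-5(1H)-one (racemic) | O=C1C=C2CCCC2CCC1 | intermediate
9 | 4-iodo-2,3,6,7,8,8a-hexahydroazulen-5(1H)-one (racemic) | O=C1C(I)=C2CCCC2CCC1 | intermediate
10 | methyl 5-oxo-1,2,3,4,5,6,7,8-octahydroazulene-4-carboxylate (racemic, enolisable) | O=C1CCCC2=C(CCC2)C1C(=O)OC | intermediate
11 | 1,1,1,3,3,3-hexafluoropropan-2-yl prop-2-enoate | C=CC(=O)OC(C(F)(F)F)C(F)(F)F | starting material
12 | methyl (4R)-4-{3-[(1,1,1,3,3,3-hexafluoropropan-2-yl)oxy]-3-oxopropyl}-5-oxo-1,2,3,4,5,6,7,8-octahydroazulene-4-carboxylate (not isolated) | O=C1CCCC2=C(CCC2)[C@@]1(CCC(=O)OC(C(F)(F)F)C(F)(F)F)C(=O)OC | intermediate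
13 | methyl (4R)-4-(3-methoxy-3-oxopropyl)-5-oxo-1,2,3,4,5,6,7,8-octahydroazulene-4-carboxylate | O=C1CCCC2=C(CCC2)[C@@]1(CCC(=O)OC)C(=O)OC | intermediate
14 | methyl (4R)-4-(3-methoxy-3-oxopropyl)-5-[(trimethylsilyl)oxy]-1,2,3,4,7,8-hexahydroazulene-4-carboxylate | C[Si](C)(C)OC1=CCCC2=C(CCC2)[C@@]1(CCC(=O)OC)C(=O)OC | intermediate
15 | 1,3,5-trimethyl-1,3,5-triazinane | CN1CN(C)CN(C)C1 | starting material
16 | methyl (4R)-4-(3-methoxy-3-oxopropyl)-6-[(methylamino)methyl]-5-oxo-1,2,3,4,5,6,7,8-octahydroazulene-4-carboxylate (both C6 epimers, azulene numbering; not isolated) | O=C1C(CNC)CCC2=C(CCC2)[C@@]1(CCC(=O)OC)C(=O)OC | intermediate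
17 | (9R,23R)-bicyclic keto lactam ester: hydroazulenone (rings C and D, C6 ketone, C12=C13) bridged from C23 to C9 by C24(=O)–N25(CH3)–C27H2 (ring B), C23 bearing CH2CH2CO2CH3 | O=C1[C@@H]2CCC3=C(CCC3)[C@@]1(CCC(=O)OC)C(=O)N(C)C2 | intermediate
18 | (9R,23R)-keto lactam ester with a trifluoroacetyl group on C17 (C17 epimers; not isolated) | O=C1[C@@H]2CCC3=C(CCC3)[C@@]1(CC(C(=O)C(F)(F)F)C(=O)OC)C(=O)N(C)C2 | intermediate
19 | (9R,23R)-α-diazo ester: 17 with N2 on C17 | O=C1[C@@H]2CCC3=C(CCC3)[C@@]1(CC(=[N+]=[N-])C(=O)OC)C(=O)N(C)C2 | intermediate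
20 | (9R,14R,17S,23R)-tetracyclic keto lactam ester, ester trans to C15 (not isolated) | O=C1[C@@H]2CCC3=C4[C@H](CC3)[C@@H](C(=O)OC)C[C@@]41C(=O)N(C)C2 | intermediate
21 | (9R,14R,17R,23R)-tetracyclic keto lactam ester (rings B to E; H14 and H17 cis, ester on the concave face) | O=C1[C@@H]2CCC3=C4[C@H](CC3)[C@H](C(=O)OC)C[C@@]41C(=O)N(C)C2 | intermediate
22 | (methoxymethyl)triphenylphosphonium chloride | COC[P+](c1ccccc1)(c1ccccc1)c1ccccc1.[Cl-] | starting material
23 | (9S,14R,17R,23R)-methyl enol ether, C6=C5H–OCH3 (E/Z mixture; not isolated) | COC=C1[C@@H]2CCC3=C4[C@H](CC3)[C@H](C(=O)OC)C[C@@]41C(=O)N(C)C2 | intermediate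
24 | (9S,14R,17R,23S)-C6-formyl lactam ester, C6–H with formyl carbon C5 (both C6 epimers) | O=CC1[C@@H]2CCC3=C4[C@H](CC3)[C@H](C(=O)OC)C[C@@]41C(=O)N(C)C2 | intermediate
25 | formaldehyde | C=O | starting material
26 | (6R,9S,14R,17R,23R)-lactam ester with C6 bearing CHO (C5, over ring C) and CH2OH (C7, over ring B) | O=C[C@]1(CO)[C@@H]2CCC3=C4[C@H](CC3)[C@H](C(=O)OC)C[C@@]41C(=O)N(C)C2 | intermediate
27 | diethyl (2-oxobutyl)phosphonate | CCC(=O)CP(=O)(OCC)OCC | starting material
28 | (6S,9S,14R,17R,23R)-(E)-enone, C6–C5H=C4H–C3(=O)–C2H2–C1H3, with C7H2OH | CCC(=O)/C=C/[C@]1(CO)[C@@H]2CCC3=C4[C@H](CC3)[C@H](C(=O)OC)C[C@@]41C(=O)N(C)C2 | intermediate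
29 | (6S,9S,14R,17R,23R)-δ-hydroxy ketone | CCC(=O)CC[C@]1(CO)[C@@H]2CCC3=C4[C@H](CC3)[C@H](C(=O)OC)C[C@@]41C(=O)N(C)C2 | intermediate
30 | (6S,9S,14R,17R,23R)-24-oxo derivative of the target (pentacyclic lactam) | CCC1=CC[C@]2(CO1)[C@@H]1CCC3=C4[C@H](CC3)[C@H](C(=O)OC)C[C@@]42C(=O)N(C)C1 | intermediate
31 | C24 O-(1,1,3,3-tetramethyldisiloxanyl) hemiaminal of 30 (C24 epimers; not isolated) | CCC1=CC[C@]2(CO1)[C@@H]1CCC3=C4[C@H](CC3)[C@H](C(=O)OC)C[C@@]42C(O[Si](C)(C)O[SiH](C)C)N(C)C1 | intermediate
32 | CNP0159589.2, (6S,9S,14R,17R,23R) | CCC1=CC[C@]2(CO1)[C@@H]1CCC3=C4[C@H](CC3)[C@H](C(=O)OC)C[C@@]42CN(C)C1 | target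

**Step count**

Total: 17 steps. Longest linear sequence: 17 steps, from cycloheptane-1,3-dione 1 to 32.

**Steps most likely to fail**

Step 11. The short-lived carbenoid may be consumed before it reaches C14–H. The C6 ketone oxygen eclipses the C22 arm and can close a five-membered carbonyl ylide, and the lactam oxygen is only slightly further away. 1,2-Hydride shift from C22, or insertion on the other face of ring D, would also erode yield or the C14 configuration. Fallback, from 17 and back at 24: the ketone is replaced before the key step by a group without a lone pair. Wittig methylenation of 17 (Ph3P=CH2 from Ph3PCH3Br and KOt-Bu, THF) would give the C6-methylene lactam ester F1, whose π lobes stand perpendicular to the C22 arm. The diazo transfer of step 10 would then proceed through the trifluoroacetyl ester F2 to the diazo ester F3. The conditions of step 11 would give, through the 17-epimer F4, the tetracyclic methylene lactam ester F5. Hydroboration with 9-BBN (trialkylborane F6) and oxidation with NaBO3·4H2O would give the primary alcohol F7, and Dess–Martin oxidation would return aldehyde 24, so that step 12 is no longer needed.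

Step 7. Conjugate addition of a hindered seven-membered dienolate to a modest acceptor may be slow, the enantioselectivity may erode, and attack through the γ-carbon may compete. Fallback, from 10 and back at 13: the acceptor is changed to acrolein, the most reactive partner for cinchona-catalysed Michael additions of β-keto esters that form quaternary centres (6′-hydroxy cinchona catalyst, CH2Cl2, −24 °C), to give the keto ester aldehyde F8. Chlorite oxidation (NaClO2, NaH2PO4, 2-methylbut-2-ene) would give the acid F9, and Me3SiCHN2 in MeOH/toluene would give diester 13.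

Step 13. Facial selectivity of C–C bond formation at C6 may be poor or reversed, and the aldol may revert. Fallback, from 24 and back at 29: the order in which the two carbons are attached to C6 is reversed, so that the face the electrophile prefers now receives C5. DBU-catalysed Michael addition of 24 to pent-1-en-3-one would give the keto aldehyde F10, in which the formyl carbon is C7. NaBH4 in MeOH at −78 °C reduces the aldehyde ahead of the ketone and gives hydroxy ketone 29.

**Further compounds**

F1 | step 11 | (9S,23S)-C6-methylene lactam ester (17 with C6=CH2) | C=C1[C@@H]2CCC3=C(CCC3)[C@@]1(CCC(=O)OC)C(=O)N(C)C2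
F2 | step 11 | C17-trifluoroacetyl derivative of F1 (C17 epimers) | C=C1[C@@H]2CCC3=C(CCC3)[C@@]1(CC(C(=O)C(F)(F)F)C(=O)OC)C(=O)N(C)C2
F3 | step 11 | (9S,23S)-C6-methylene α-diazo ester | C=C1[C@@H]2CCC3=C(CCC3)[C@@]1(CC(=[N+]=[N-])C(=O)OC)C(=O)N(C)C2
F4 | step 11 | (9S,14R,17S,23S)-tetracyclic methylene lactam ester (17-epimer) | C=C1[C@@H]2CCC3=C4[C@H](CC3)[C@@H](C(=O)OC)C[C@@]41C(=O)N(C)C2
F5 | step 11 | (9S,14R,17R,23S)-tetracyclic methylene lactam ester | C=C1[C@@H]2CCC3=C4[C@H](CC3)[C@H](C(=O)OC)C[C@@]41C(=O)N(C)C2
F6 | step 11 | B-alkyl-9-borabicyclo[3.3.1]nonane adduct of F5 (boron on C7; C6 epimers) | C1CC2CCCC(C1)B2CC1[C@@H]2CCC3=C4[C@H](CC3)[C@H](C(=O)OC)C[C@@]41C(=O)N(C)C2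
F7 | step 11 | (9S,14R,17R,23S)-C6-hydroxymethyl lactam ester (C6 epimers) | OCC1[C@@H]2CCC3=C4[C@H](CC3)[C@H](C(=O)OC)C[C@@]41C(=O)N(C)C2
F8 | step 7 | methyl (4R)-5-oxo-4-(3-oxopropyl)-1,2,3,4,5,6,7,8-octahydroazulene-4-carboxylate | O=C1CCCC2=C(CCC2)[C@@]1(CCC=O)C(=O)OC
F9 | step 7 | 3-[(4R)-4-(methoxycarbonyl)-5-oxo-1,2,3,4,5,6,7,8-octahydroazulen-4-yl]propanoic acid | O=C1CCCC2=C(CCC2)[C@@]1(CCC(=O)O)C(=O)OC
F10 | step 13 | (6S,9S,14R,17R,23R)-keto aldehyde: C6 bearing CHO (C7) and CH2CH2C(=O)CH2CH3 | CCC(=O)CC[C@]1(C=O)[C@@H]2CCC3=C4[C@H](CC3)[C@H](C(=O)OC)C[C@@]41C(=O)N(C)C2
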